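If a remedy that added no incoming ligand was to beat green in Tuesday's flask, the complex with two exchanged had to climb past a line drawn by the charge itself, so I began from that line.

| flask | starting complex | incoming ligand | leaving ligand | temperature | remark | time |
|---|---|---|---|---|---|---|
| Tuesday's | 1.8 M | 0.60 equiv | 1 equiv | 80 °C | the very flask that is asked about, followed so far |  |
| Sunday's | 1.8 M | 0.60 equiv | 1 equiv | 65 °C | run made earlier |  |
| flask | 1.8 M | 0.600 equiv | 1.00 equiv | 80 °C |  | 12 h |

- Tuesday's (time / h: complex with two exchanged / %, starting complex / %): 1.00: 9.3, 64.1; 3.00: 17.3, 65.4; 6.00: 21.6, 66.1; 8.00: 23.7, 68.5; 12.0: 23.5, 68.0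
- Sunday's (time / h: complex with two exchanged / %, starting complex / %): 2.00: 6.9, 64.4; 6.00: 15.4, 61.1; 12.0: 16.2, 63.8; 15.0: 21.6, 62.7; 25.0: 21.7, 66.4

(readings scatter by 1 percentage point)

- green: at 12 h add incoming ligand, 50.0% of the amount charged, then wait 6.0 h
- violet: change nothing and wait 6.0 h more
- teal: at 12 h raise the temperature by 10 K, then wait 6.0 h
- red: at 12 h take out 90% of the leaving ligand then present, then wait 6.0 h

- the volume of additions can be left aside
- on the list of suspects stand: starting complex + incoming ligand <-> leaving ligand + complex with one exchanged; complex with one exchanged + incoming ligand <-> leaving ligand + complex with two exchanged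

- complex with two exchanged, in percent of the starting complex first charged, at 12 h
- the remedy with the largest gain of complex with two exchanged, or "none" below 2 percentage points (green / violet / teal / red / none)
- complex with two exchanged present, in percent of the starting complex first charged, after green
- complex with two exchanged present, in percent of the starting complex first charged, after teal

Each complex with two exchanged holds two incoming ligands. When I counted totals instead of rates, time dropped out: at any moment the incoming ligand gone equals the complex with one exchanged plus two for each complex with two exchanged, so the total of complex with two exchanged came to one for two of the ligand gone at best. That gave me a ceiling, half the incoming ligand charged, as a fraction of the starting complex charged: 30.0%. Tuesday's last two readings averaged 23.6%, so they stood at 78.7% of the ceiling. I called this share the ligand fill, the plateau of complex with two exchanged over its ceiling. Sunday's flask, at 65 °C, read 72.2% from its last two readings.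

Green's dose lifted the ceiling to 45.0%. If the fill held, green reached 35.4%, a gain of 12 percentage points. To match that under the old ceiling, a rival adding no ligand needed a fill of 118%, which is more ligand than the flask was charged with. It had 6.4 points of room, less than green's gain. So I chose green.

The forecast gave 23.7% at 12 h, named green, and put green at 35% and teal at 24.3%, holding that “ligand supply is the limit”.

    starting complex + incoming ligand ⇌ leaving ligand + complex with one exchanged (K = 4.72, k = 3.49 × 10⁻⁴ /M/s, Ea = 65.0 kJ/mol, ΔH = −27.0 kJ/mol)
    complex with one exchanged + incoming ligand ⇌ leaving ligand + complex with two exchanged (K = 120, k = 2.73 × 10⁻⁴ /M/s, Ea = 77.0 kJ/mol, ΔH = −20.0 kJ/mol)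
    (constants at 80 °C)

The flask gave 23.3% at 12 h, a fill of 77.7%. The best remedy was green, which gained 13 points and reached 35.9%, a fill of 79.8%, while teal ended at 23.7%. The main reason the flask held no more at 12 h was the running short of incoming ligand, of which 7.29% of its own charge stood free at 12.0 h. The simulated run with that shortage taken away held 92.2% against 23.3%. The neighbour flask charged with 1.50 equiv of incoming ligand had a ceiling of 75.0% and held 63.3%, a fill of 84.4%.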